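Readings and results were generated by integration for an exercise; the scatter is artificial.

I counted turnovers.

in all of them: starting material 0.40 M; free catalyst 0.5 mol%

| charge | reagent | temperature | remark | time |
|---|---|---|---|---|
| amber | 1.6 equiv | 130 °C | run made earlier |  |
| east | 1.05 equiv | 130 °C |  | 12 min |
| west | 1.05 equiv | 110 °C |  | 12 min |
| north-west | 1.05 equiv | 90 °C |  | 12 min |
| south | 1.05 equiv | 70 °C |  | 12 min |

- amber (time / min: open intermediate / %, target / %, starting material / %): 0.333: 51.8, 5.0, 10.0; 0.833: 50.6, 15.0, 0.4; 1.50: 40.4, 26.8, 0; 2.50: 28.1, 39.1, 0; 4.00: 15.8, 50.8, 0

(standard deviation of a reading: 0.5 percentage points)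

- what was read earlier has a scatter of 0.5 percentage points, one standard deviation
- the earlier runs do not show what temperature does; that part of a forecast is a guess

- the flask with the highest amount of open intermediate, in percent of the starting material charged ("all alike" if they lie within 1.5 percentage points) (east / west / north-west / south / all alike)
- final open intermediate, as a percentage of the starting material charged, in east
- final open intermediate, as a percentage of the starting material charged, in west
- final open intermediate, as a percentage of the starting material charged, in north-west
- final open intermediate, as a percentage of the starting material charged, in south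

1. The measure. In amber, target rose from 39.1% to 50.8% between the last two readings. Target gained per minute, divided by the catalyst loading, gave 15.6 min⁻¹. That reading is the number of turnovers each charged catalyst made per minute over that stretch, the turnover rate (turnover frequency).

2. The bill. Open intermediate and target together stood at 66.6% at the last amber reading. Carrying that amount to target at this loading asked 133 turnovers of each catalyst.

3. Time. Held steady for 12 min, amber's rate came to 187 turnovers, more than the bill.

4. Reagent. Amber shows one reagent level, so I assumed by hand that the rate follows the charge, going from 1.6 equiv to 1.05 equiv. That gave 10.2 min⁻¹ for east. The bill then took 13.0 min, longer than the time allowed, so I expected 5.18% open intermediate in east.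

5. Temperature. Amber shows nothing here, so I guessed that the rate falls by a factor of 4 per step of cooling and kept the bill unchanged. That gave 51.2% in west, 62.8% in north-west and 65.6% in south. My choice was therefore south.

The forecast differed from my reckoning. It chose north-west, with 1.2% in east, 22% in west, 46% in north-west and 42% in south. Its words were: “The maximum lies at the cooler temperatures; north-west versus south is uncertain.”

The flasks gave south as the highest: 6.40% in east, 38.0% in west, 70.8% in north-west and 85.3% in south.

    starting material + free catalyst → free catalyst + open intermediate (k = 560 L mol⁻¹ min⁻¹, Ea = 56.0 kJ mol⁻¹)
    free catalyst + open intermediate ⇌ catalyst intermediate (K = 1.60 L mol⁻¹, k = 1600 L mol⁻¹ min⁻¹, Ea = 50.0 kJ mol⁻¹, ΔH = 19.0 kJ mol⁻¹)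
    reagent + catalyst intermediate → free catalyst + target (k = 18.0 L mol⁻¹ min⁻¹, Ea = 69.0 kJ mol⁻¹)
    2 starting material → self-condensation product (k = 0.480 L mol⁻¹ min⁻¹, Ea = 86.0 kJ mol⁻¹)
    (constants at 90 °C)

South held 85.3% open intermediate at 12.0 min, when it was still being made 2.48 times faster than it was used up, each step taken net. South's 2.66% target meant an average turnover rate of 0.443 min⁻¹ over 12 min, far below the 15.6 min⁻¹ read in amber. For the neighbour of south with 0.3 mol% free catalyst, south's average rate gave 1.59% target, and that flask held 1.35%.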